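**Retrosynthetic overview**

1. Numbering: ring C1 (carbinol, CH3/OH), C2 (side chain), C3 (gem-dimethyl), C4–C6 (CH2); side chain C1′–C13′ from the ring. The C2′–C3′ bond is cut (B-alkyl Suzuki–Miyaura) into vinylcyclohexanol 6 and the C14 (E)-alkenyl iodide 16, which comes from geraniol, propyne and MeI.
2. 6 comes from β-hydroxy aldehyde 5 by methylenation; with C1′ at the aldehyde level, C1–C2 is an aldol bond.
3. The only ring is closed in the key step by making C4–C5 and C1–C2 in one flask: a [3+3] union of a C2–C3–C4 unit with C5–C6–C1(CH3)=O of methyl vinyl ketone.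
4. Enabling feature: C3 is a quaternary gem-dimethyl carbon lying 1,3 between C2 and C4, so C2–C3–C4 and C1′ can be stored as the strained ring of 3,3-dimethylcyclobutanol. β-Scission of its alkoxy radical frees a non-rearranging primary radical at C4 and an aldehyde at C1′ that makes C2 enolisable; the tertiary carbinol C1 with its methyl is the enone carbonyl.
5. Both stereocentres (C1, C2) are set in the aldol half of the key step by L-proline; the chain geometry comes from geraniol and a syn-hydrozirconation.

Key step: step 2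

Remark: L-proline is assumed to induce the same sense as in its anti-aldol reactions of aldehyde donors, i.e. (S) at the enamine carbon; were the sense opposite, D-proline would be used.

**Step 1**
Reactants: 1 3,3-dimethylcyclobutan-1-one
Product: 2 3,3-dimethylcyclobutan-1-ol
Conditions: NaBH4, MeOH, 0 °C
Reagents that add atoms: none
Why: Borohydride reduction of the ketone should give the achiral secondary cyclobutanol; no stereocentre arises.

**Step 2**
Reactants: 2 3,3-dimethylcyclobutan-1-ol; 3 but-3-en-2-one (methyl vinyl ketone)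
Product: 5 (1S,2S)-2-hydroxy-2,6,6-trimethylcyclohexane-1-carbaldehyde, via 3,3-dimethyl-7-oxooctanal 4 (not isolated)
Conditions: CeCl3 (5 mol%), n-Bu4NCl (15 mol%), MeCN, 400 nm LEDs, 25 °C; then evaporation of volatiles, L-proline (20 mol%), CH2Cl2, 25 °C
Reagents that add atoms: none
Why: Under 400 nm light the tetravalent cerium alkoxide of 2 undergoes ligand-to-metal charge transfer to an alkoxy radical, whose strain-driven β-scission (both ring bonds are equivalent) leaves a primary radical at the future C4 and an aldehyde at C1′; Giese addition to 3 forms C4–C5 and the α-keto radical is reduced by trivalent cerium and protonated to 4, the closest known type being the cerium-photocatalysed ring-opening addition of cycloalkanols to electron-poor alkenes. After excess 3 is evaporated, L-proline condenses with the aldehyde and the (E)-enamine adds to the methyl ketone, which forms C1–C2; the closest known type is the proline-catalysed enolexo aldolisation of dicarbonyl compounds. The ring closes in the 6-enolexo-exo-trig mode through a chair. C2 is set by the catalyst, whose carboxylic acid delivers the ketone to one enamine face ((S), as in proline anti-aldols of aldehyde donors), and C1 follows because that acid hydrogen-bonds the ketone oxygen next to the enamine nitrogen, which places oxygen equatorial and the methyl group axial and so should give the trans aldol. The step needs one donor and one acceptor: C3 is quaternary, so the radical has nothing to rearrange to and the aldehyde has only C2 to enolise, the aldehyde forms its enamine far faster than the ketone, and the only ring size within reach of that enamine is six.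

**Step 3**
Reactants: 5 (1S,2S)-2-hydroxy-2,6,6-trimethylcyclohexane-1-carbaldehyde
Product: 6 (1S,2S)-2-ethenyl-1,3,3-trimethylcyclohexan-1-ol
Conditions: Zn, CH2Br2, TiCl4, THF, 0 → 25 °C
Reagents that add atoms: dibromomethane, BrCBr
Why: Takai–Lombardo methylenation uses a non-basic gem-dimetallic reagent, so the aldehyde should become the vinyl group without retro-aldol cleavage or epimerisation at C2; no new stereocentre.

**Step 4**
Reactants: 7 geraniol
Product: 8 tert-butyl{[(2E)-3,7-dimethylocta-2,6-dien-1-yl]oxy}dimethylsilane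
Conditions: TBSCl, imidazole, DMF, 25 °C
Reagents that add atoms: tert-butyldimethylsilyl chloride, CC(C)(C)[Si](C)(C)Cl
Why: Imidazole-promoted silyl ether formation masks the primary allylic alcohol for the organometallic steps.

**Step 5**
Reactants: 8 tert-butyl{[(2E)-3,7-dimethylocta-2,6-dien-1-yl]oxy}dimethylsilane
Product: 9 (2E,6E)-8-{[tert-butyl(dimethyl)silyl]oxy}-2,6-dimethylocta-2,6-dien-1-ol
Conditions: SeO2 (0.1 equiv), t-BuOOH, salicylic acid (0.1 equiv), CH2Cl2, 0 → 25 °C
Reagents that add atoms: tert-butyl hydroperoxide, CC(C)(C)OO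
Why: Catalytic SeO2 allylic oxidation (ene reaction, then [2,3]-sigmatropic shift) should attack the electron-rich terminal isopropylidene group at its (E)-methyl and give the (E)-allylic alcohol, the 2,3-alkene being deactivated by the allylic silyloxy group.

**Step 6**
Reactants: 9 (2E,6E)-8-{[tert-butyl(dimethyl)silyl]oxy}-2,6-dimethylocta-2,6-dien-1-ol
Product: 10 {[(2E,6E)-8-bromo-3,7-dimethylocta-2,6-dien-1-yl]oxy}(tert-butyl)dimethylsilane
Conditions: CBr4, PPh3, CH2Cl2, 0 °C
Reagents that add atoms: tetrabromomethane, BrC(Br)(Br)Br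
Why: The Appel reaction converts the primary allylic alcohol into the bromide by SN2 displacement of the oxyphosphonium ion, without allylic transposition.

**Step 7**
Reactants: 10 {[(2E,6E)-8-bromo-3,7-dimethylocta-2,6-dien-1-yl]oxy}(tert-butyl)dimethylsilane; 11 propyne
Product: 14 tert-butyl{[(2E,6E)-3,7-dimethyldodeca-2,6-dien-10-yn-1-yl]oxy}dimethylsilane, via 1,3-dilithiopropyne 12 (not isolated), via lithium alkynide 13 (not isolated)
Conditions: 11, n-BuLi (2 equiv), TMEDA, Et2O/hexane, −78 → 0 °C; then 10, −78 → 0 °C; then MeI, 0 → 25 °C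
Reagents that add atoms: iodomethane, CI
Why: Propargylation of an allylic bromide with 1,3-dilithiopropyne, which alkylates at its sp3 carbon by SN2 with retention of alkene geometry, followed by C-methylation of the resulting lithium alkynide in the same flask.

**Step 8**
Reactants: 14 tert-butyl{[(2E,6E)-3,7-dimethyldodeca-2,6-dien-10-yn-1-yl]oxy}dimethylsilane
Product: 16 tert-butyl{[(2E,6E,10E)-11-iodo-3,7-dimethyldodeca-2,6,10-trien-1-yl]oxy}dimethylsilane, via alkenylzirconocene chloride 15 (not isolated)
Conditions: Cp2Zr(H)Cl (1.5 equiv), THF, 25 → 40 °C; then I2, 0 °C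
Reagents that add atoms: iodine, II
Why: Hydrozirconation is a syn addition that, with excess reagent under equilibrating conditions, should place zirconium on the less hindered methyl-bearing alkyne carbon, and iodinolysis with retention gives the (E)-2-iodoalkene; the trisubstituted alkenes do not react.

**Step 9**
Reactants: 6 (1S,2S)-2-ethenyl-1,3,3-trimethylcyclohexan-1-ol; 16 tert-butyl{[(2E,6E,10E)-11-iodo-3,7-dimethyldodeca-2,6,10-trien-1-yl]oxy}dimethylsilane
Product: 18 (1S,2S)-2-[(3E,7E,11E)-13-{[tert-butyl(dimethyl)silyl]oxy}-3,7,11-trimethyltrideca-3,7,11-trien-1-yl]-1,3,3-trimethylcyclohexan-1-ol, via B-alkyl-9-borabicyclononane 17 (not isolated)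
Conditions: 9-BBN (2.5 equiv), THF, 25 → 60 °C; then 16, Pd(dppf)Cl2 (5 mol%), AsPh3, Cs2CO3, DMF/H2O, 25 → 50 °C
Reagents that add atoms: none
Why: Anti-Markovnikov hydroboration of the vinyl group followed by B-alkyl Suzuki–Miyaura coupling should join C2′ to C3′ with retention of the (E) geometry of the iodide; the ring stereocentres are not touched and the free tertiary alcohol is tolerated.

**Step 10**
Reactants: 18 (1S,2S)-2-[(3E,7E,11E)-13-{[tert-butyl(dimethyl)silyl]oxy}-3,7,11-trimethyltrideca-3,7,11-trien-1-yl]-1,3,3-trimethylcyclohexan-1-ol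
Product: 19 preluffariellolide A
Conditions: TBAF, THF, 0 → 25 °C
Reagents that add atoms: none
Why: Fluoride-induced desilylation releases the primary allylic alcohol; the tertiary alcohol and the alkenes are unaffected.

**Compound list**

1 | 3,3-dimethylcyclobutan-1-one | CC1(C)CC(=O)C1 | starting material
2 | 3,3-dimethylcyclobutan-1-ol | CC1(C)CC(O)C1 | intermediate
3 | but-3-en-2-one (methyl vinyl ketone) | CC(=O)C=C | starting material
4 | 3,3-dimethyl-7-oxooctanal | CC(=O)CCCC(C)(C)CC=O | intermediate
5 | (1S,2S)-2-hydroxy-2,6,6-trimethylcyclohexane-1-carbaldehyde | O=C[C@H]1C(C)(C)CCC[C@]1(C)O | intermediate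
6 | (1S,2S)-2-ethenyl-1,3,3-trimethylcyclohexan-1-ol | C=C[C@H]1C(C)(C)CCC[C@]1(C)O | intermediate
7 | geraniol, (2E)-3,7-dimethylocta-2,6-dien-1-ol | OC/C=C(\C)CCC=C(C)C | starting material
8 | tert-butyl{[(2E)-3,7-dimethylocta-2,6-dien-1-yl]oxy}dimethylsilane | CC(C)(C)[Si](C)(C)OC/C=C(\C)CCC=C(C)C | intermediate
9 | (2E,6E)-8-{[tert-butyl(dimethyl)silyl]oxy}-2,6-dimethylocta-2,6-dien-1-ol | CC(C)(C)[Si](C)(C)OC/C=C(\C)CC/C=C(\C)CO | intermediate
10 | {[(2E,6E)-8-bromo-3,7-dimethylocta-2,6-dien-1-yl]oxy}(tert-butyl)dimethylsilane | CC(C)(C)[Si](C)(C)OC/C=C(\C)CC/C=C(\C)CBr | intermediate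
11 | propyne | CC#C | starting material
12 | 1,3-dilithiopropyne | [Li]CC#C[Li] | intermediate
13 | lithium alkynide of the propargylated chain, {(6E,10E)-12-{[tert-butyl(dimethyl)silyl]oxy}-6,10-dimethyldodeca-6,10-dien-1-yn-1-yl}lithium | CC(C)(C)[Si](C)(C)OC/C=C(\C)CC/C=C(\C)CCC#C[Li] | intermediate
14 | tert-butyl{[(2E,6E)-3,7-dimethyldodeca-2,6-dien-10-yn-1-yl]oxy}dimethylsilane | CC(C)(C)[Si](C)(C)OC/C=C(\C)CC/C=C(\C)CCC#CC | intermediate
15 | (E)-alkenylzirconocene chloride, zirconium on C11 of the chain | CC(C)(C)[Si](C)(C)OC/C=C(\C)CC/C=C(\C)CC/C=C(\C)[Zr](Cl)(C1C=CC=C1)C1C=CC=C1 | intermediate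
16 | tert-butyl{[(2E,6E,10E)-11-iodo-3,7-dimethyldodeca-2,6,10-trien-1-yl]oxy}dimethylsilane | CC(C)(C)[Si](C)(C)OC/C=C(\C)CC/C=C(\C)CC/C=C(\C)I | intermediate
17 | (1S,2S)-2-[2-(9-borabicyclo[3.3.1]nonan-9-yl)ethyl]-1,3,3-trimethylcyclohexan-1-ol | C1CCC2CCCC1B2CC[C@H]1C(C)(C)CCC[C@]1(C)O | intermediate
18 | (1S,2S)-2-[(3E,7E,11E)-13-{[tert-butyl(dimethyl)silyl]oxy}-3,7,11-trimethyltrideca-3,7,11-trien-1-yl]-1,3,3-trimethylcyclohexan-1-ol | CC(C)(C)[Si](C)(C)OC/C=C(\C)CC/C=C(\C)CC/C=C(\C)CC[C@H]1C(C)(C)CCC[C@]1(C)O | intermediate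
19 | preluffariellolide A, (1S,2S)-2-[(3E,7E,11E)-13-hydroxy-3,7,11-trimethyltrideca-3,7,11-trien-1-yl]-1,3,3-trimethylcyclohexan-1-ol | C/C(=C\CO)CC/C=C(\C)CC/C=C(\C)CC[C@H]1C(C)(C)CCC[C@]1(C)O | target

**Step count and risks**

Total: 10 steps. Longest linear sequence: 7 steps (steps 4–10, from geraniol); the ring branch is 5 steps (1, 2, 3, 9, 10).

Step 2 is the most likely to fail. The relay can break down at the radical stage: the α-keto radical may close back onto the formyl group, chlorine or alkoxy radicals may abstract the aldehyde hydrogen, and 3 may oligomerise. Cerium salts carried into the amine stage may also open an unselective background aldol. The fallback separates the two bond formations and sets out from 2. Alkoxy-radical β-fragmentation with iodine-atom capture (PhI(OAc)2, I2, visible light) should give 4-iodo-3,3-dimethylbutanal F1. A tin-hydride Giese addition of F1 to 3 (Bu3SnH, AIBN, benzene, 80 °C), in which hydrogen transfer to the adduct radical is fast, should then give 4. Here 4 is isolated and purified, and it comes back to the route when it is closed with L-proline in CH2Cl2 as a separate, metal-free operation to 5.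

Step 3 is second. The Lewis-acidic titanium reagent may trigger retro-aldol cleavage or ionisation at the tertiary carbinol, or enolisation may epimerise C2. The fallback sets out from 5 and protects before a basic olefination. Silylation (Et3SiOTf, 2,6-lutidine, −78 °C) should give (1S,2S)-2,6,6-trimethyl-2-[(triethylsilyl)oxy]cyclohexane-1-carbaldehyde F2, which can no longer undergo retro-aldol cleavage. Wittig methylenation (Ph3PCH3Br, KN(SiMe3)2, THF, −78 → 0 °C) should give triethyl{[(1S,2S)-2-ethenyl-1,3,3-trimethylcyclohexyl]oxy}silane F3, and TBAF returns the route to 6.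

Step 8 is third. Hydrometalation may occur partly at the wrong alkyne carbon (zirconium on C10), which would give a regioisomeric iodide that is hard to separate. The fallback sets out from 13 in the flask of step 7 and fixes the regiochemistry with silicon. Quenching 13 with Me3SiCl in place of MeI should give tert-butyl{[(2E,6E)-3,7-dimethyl-11-(trimethylsilyl)undeca-2,6-dien-10-yn-1-yl]oxy}dimethylsilane F4. Anti hydroalumination with i-Bu2AlH in hexane, which puts aluminium only on the silyl-bearing carbon, should give the α-silyl alkenylalane F5. MeLi converts it into the lithium alkenyl(methyl)diisobutylaluminate F6, and MeI should then give tert-butyl{[(2E,6E,10E)-3,7-dimethyl-11-(trimethylsilyl)dodeca-2,6,10-trien-1-yl]oxy}dimethylsilane F7. Ipso-iododesilylation with N-iodosuccinimide, with retention, comes back to the route at 16.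

Further compounds
F1 | step 2 | 4-iodo-3,3-dimethylbutanal | O=CCC(C)(C)CI
F2 | step 3 | (1S,2S)-2,6,6-trimethyl-2-[(triethylsilyl)oxy]cyclohexane-1-carbaldehyde | O=C[C@H]1C(C)(C)CCC[C@]1(C)O[Si](CC)(CC)CC
F3 | step 3 | triethyl{[(1S,2S)-2-ethenyl-1,3,3-trimethylcyclohexyl]oxy}silane | C=C[C@H]1C(C)(C)CCC[C@]1(C)O[Si](CC)(CC)CC
F4 | step 8 | tert-butyl{[(2E,6E)-3,7-dimethyl-11-(trimethylsilyl)undeca-2,6-dien-10-yn-1-yl]oxy}dimethylsilane | CC(C)(C)[Si](C)(C)OC/C=C(\C)CC/C=C(\C)CCC#C[Si](C)(C)C
F5 | step 8 | [(1E,5E,9E)-11-{[tert-butyl(dimethyl)silyl]oxy}-5,9-dimethyl-1-(trimethylsilyl)undeca-1,5,9-trien-1-yl]bis(2-methylpropyl)alane | CC(C)(C)[Si](C)(C)OC/C=C(\C)CC/C=C(\C)CC/C=C(\[Al](CC(C)C)CC(C)C)[Si](C)(C)C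
F6 | step 8 | lithium [(1E,5E,9E)-11-{[tert-butyl(dimethyl)silyl]oxy}-5,9-dimethyl-1-(trimethylsilyl)undeca-1,5,9-trien-1-yl](methyl)bis(2-methylpropyl)aluminate | CC(C)(C)[Si](C)(C)OC/C=C(\C)CC/C=C(\C)CC/C=C(\[Al-](C)(CC(C)C)CC(C)C)[Si](C)(C)C.[Li+]
F7 | step 8 | tert-butyl{[(2E,6E,10E)-3,7-dimethyl-11-(trimethylsilyl)dodeca-2,6,10-trien-1-yl]oxy}dimethylsilane | CC(C)(C)[Si](C)(C)OC/C=C(\C)CC/C=C(\C)CC/C=C(\C)[Si](C)(C)C
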